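## Analysis of the target

Target 22 is an isoflavone: a 4H-chromen-4-one in which the benzo ring A is fused to the pyranone ring C, with ring B (3-hydroxy-4,5-dimethoxyphenyl) on C3 and hydrogen on C2. It has no stereocentre and no double bond of defined geometry, so every problem is one of regiochemistry and of telling oxygens apart. Ring A is fully substituted: OH on C5, OMe on C6, OH on C7, OH on C8, with C4a and C8a belonging to ring C. The single methyl ether of ring A lies between two free hydroxyls, so the oxygens on C5, C7, C8 and C3' must be carried in a form that can be removed while three methyl ethers stay. The free 5,8-hydroquinone is readily oxidised to a quinone, above all in base, and C2 of ring C is a vinylogous formate carbon that hydroxide or alkoxide can open; the phenols are therefore best freed last, under acidic and non-oxidising conditions. The strategy rests on one feature: O1 and C4 are bound to the neighbouring ring A carbons C8a and C4a, and C4a is flanked by the oxygen-bearing C5. This is the pattern left when an oxygen nucleophile and then an acyl group add across a 3-alkoxybenzyne. If C8 is kept as C–H at that stage, the C5/C6/C7 pattern (isopropoxy, methoxy, isopropoxy) derives from a phenol that is symmetric about the C6–OMe axis, and C8 lies para to the C5 hydroxyl, where a phenol-directed oxidation can place the last oxygen.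

## Retrosynthetic reasoning

**22 back to 21.** The last bonds cut are the two O–isopropyl bonds at C7 and C3' of 5,8-dihydroxy-7-isopropoxy-6-methoxy-3-(3-isopropoxy-4,5-dimethoxyphenyl)-4H-chromen-4-one 21. Secondary alkyl aryl ethers ionise under a boron Lewis acid at temperatures where methyl ethers are inert, so masked hydroxyls and true methoxyls can be distinguished. The step is acidic and non-oxidising, which suits the hydroquinone it sets free.

**21 back to 19.** The C8–O bond is cut next. The oxygen is left out until after the ring-forming step because an aryne flanked by alkoxy groups on both sides would have no regiochemical bias. In 5-hydroxy compound 19, C8 is the only free position of ring A and is para to the C5 hydroxyl, which is what an Elbs persulfate oxidation requires (through aryl sulfate 20). Ring B must carry no free phenol here, which is why its C3' oxygen stays protected.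

**19 back to 18.** Only the C5 O–isopropyl bond of the fully protected isoflavone 18 is cut. This ether is peri to the C4 carbonyl and is the one a stoichiometric Lewis acid cleaves through a six-membered chelate.

**18 back to 16 and 8.** Here the bonds O1–C8a and C4–C4a are cut together. Ring A becomes aryne 17, released from silyl triflate 16. The rest becomes formyl ester 8, which holds C2, C3, C4 and ring B. The cut divides the molecule into two halves of similar size and makes both ring A–ring C bonds in one operation. The forward reaction must put the enol oxygen on C8a and the ester carbon on C4a, not the reverse.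

**16 back to 13, 12, 10 and 9.** The C–Si and O–S bonds of 16 go back to bromophenol 13 by O-silylation (14), bromine–lithium exchange with retro-Brook shift (15) and triflation. Bromophenol 13 comes from phenol 12 by ortho-bromination; because 12 is symmetric, its two ortho positions are the same and no regiochemical question arises. The phenol C–O bond of 12 is traced to the only unhindered C–H of 10 by borylation (11) and oxidation, and 10 is the bis-isopropyl ether of 2-methoxyresorcinol 9.

**8 back to 6, 7, 4, 2 and 1.** The C2–C3 bond of 8 is a Claisen bond between arylacetate 6 and methyl formate 7. The carboxyl carbon of 6 (the future C4) is added to aldehyde 2 by one-carbon homologation to nitrile 4 (through 3) and Pinner methanolysis (through 5). Aldehyde 2 is the isopropyl ether of 3-hydroxy-4,5-dimethoxybenzaldehyde 1.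

## Alternatives that were turned down

**Alternative 1:** Ring A is cut at C4a–C5 and treated as a folded polyketide chain on a preformed ring C. The precursor would be methyl 2-methoxy-4-(methoxymethoxy)-4-{5-[3-(methoxymethoxy)-4,5-dimethoxyphenyl]-4-oxo-4H-pyran-2-yl}-3-oxobutanoate A2. Base would form its extended enolate, the pyranone carbon that becomes C4a would attack the terminal ester (6-exo-trig Claisen), and enolisation would give 5,7-dihydroxy-6-methoxy-8-(methoxymethoxy)-3-[3-(methoxymethoxy)-4,5-dimethoxyphenyl]-4H-chromen-4-one A1, two acetal cleavages away from 22.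
- For it: all four ring A oxygens arrive at the right oxidation level and already differentiated. No late C–H oxidation and no selective dealkylation is needed; on this point it is stronger than the chosen route.
- Against it: A2 is a densely oxygenated tricarbonyl chain that needs a long linear assembly on a 3-arylpyranone. Its most acidic hydrogen lies between the ketone and the ester, so the first enolate formed deactivates the ester that must be attacked. The carbon nucleophile is the weakly nucleophilic α-carbon of a vinylogous ester, and O-acylation and retro-Claisen cleavage are open to the same anion.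
- In its place the chosen strategy offers two four-step fragments from simple aromatics and a ring closure whose regiochemistry depends on one substituent.

**Alternative 2:** Ring C is cut at C3–C4. The aldehyde–ketone 3,4,6-tri-isopropoxy-5-methoxy-2-[2-(3-isopropoxy-4,5-dimethoxyphenyl)-2-oxoethoxy]benzaldehyde A4 would be treated with a triazolium-derived N-heterocyclic carbene and an amine base. The acyl anion equivalent from the aldehyde would add to the ketone carbon (6-exo-trig crossed benzoin) to give racemic 3-hydroxy-5,7,8-tri-isopropoxy-6-methoxy-3-(3-isopropoxy-4,5-dimethoxyphenyl)chroman-4-one A3. Dehydration across C2–C3 would give 5,7,8-tri-isopropoxy-6-methoxy-3-(3-isopropoxy-4,5-dimethoxyphenyl)-4H-chromen-4-one A5, and four dealkylations would give 22.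
- For it: intramolecular aldehyde–ketone benzoin closure to 3-hydroxychromanones is a known reaction type, so the ring closure is better precedented than the aryne step. It is mild, the new stereocentre is erased, and no oxidation at C8 is needed.
- Against it: the difficulty moves into A4, a hexasubstituted benzaldehyde with four oxygens in a fixed unsymmetrical order; symmetry cannot be used because C8 is already oxygenated. The aldehyde lies between two ortho alkoxy groups, so it is hindered and electron-rich. The ketol is not an aldol that eliminates by itself; it needs a separate activation to lose water.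
- The chosen route forms two bonds where this one forms one, and draws its ring A from a symmetric phenol in four steps.

**Alternative 3:** Ring A is built from a squaric ester. The mixed squarate 3-isopropoxy-4-methoxycyclobut-3-ene-1,2-dione A8 would take up a pyranone metallated at the future C4a to give racemic 4-hydroxy-2-isopropoxy-3-methoxy-4-[5-(3-isopropoxy-4,5-dimethoxyphenyl)-4-oxo-4H-pyran-3-yl]cyclobut-2-en-1-one A7. Heating would open the four-membered ring to a vinylketene, which would close onto the pyranone double bond (forming C8–C8a) and tautomerise to 5,8-dihydroxy-7-isopropoxy-6-methoxy-3-(3-isopropoxy-4,5-dimethoxyphenyl)-4H-chromen-4-one A6 (Moore rearrangement).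
- For it: A6 is identical with 21, reached without persulfate oxidation and without selective dealkylation, in a reagent-free thermal step. On the end-game it is stronger than the chosen route.
- Against it: the order OMe at C6 and O-isopropyl at C7 is decided by which carbonyl of A8 is attacked, and the two differ only in a remote alkyl group, so no real control is expected. A 4-pyranone metallated next to its carbonyl is hard to generate without ring opening or self-addition. The electrocyclisation must engage an electron-poor, cross-conjugated double bond. Ring B has to be on the pyranone first, so the sequence is linear.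
- The chosen route fixes the C6/C7 pattern by the symmetry of phenol 12 and is convergent.

Key step: step 9

## Route

Remark on the chemistry: formyl ester 8 is written as its aldehyde tautomer; it is assumed to exist mainly as the hydrogen-bonded Z-enol, and its α-stereocentre is labile and of no consequence. Compounds 1, 7 and 9 are assumed to be commercial.

Step 1
Reactants: 1 3-hydroxy-4,5-dimethoxybenzaldehyde
Product: 2 3-isopropoxy-4,5-dimethoxybenzaldehyde
Conditions: 2-bromopropane, K2CO3, DMF, 60 °C
Reagents that add atoms: 2-bromopropane, CC(C)Br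
Why: Williamson ether synthesis on the only phenol. The isopropyl ether should survive all later basic steps and can be removed at the end without loss of the methyl ethers.

Step 2
Reactants: 2 3-isopropoxy-4,5-dimethoxybenzaldehyde
Product: 4 2-(3-isopropoxy-4,5-dimethoxyphenyl)acetonitrile, via vinylformamide 3 (not isolated)
Conditions: TosMIC, KOtBu, DME, −30 °C; then MeOH, reflux
Reagents that add atoms: p-toluenesulfonylmethyl isocyanide (TosMIC), Cc1ccc(cc1)S(=O)(=O)C[N+]#[C-]
Why: van Leusen reductive cyanation of an aldehyde. The TosMIC anion adds to the aldehyde, the oxazoline opens to vinylformamide 3, and methanol removes the formyl group; loss of sulfinate then gives the homologated nitrile.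

Step 3
Reactants: 4 2-(3-isopropoxy-4,5-dimethoxyphenyl)acetonitrile
Product: 6 methyl 2-(3-isopropoxy-4,5-dimethoxyphenyl)acetate, via imidate hydrochloride 5 (not isolated)
Conditions: HCl (g), MeOH, 0 °C to rt; then H2O, rt
Reagents that add atoms: methanol, CO; water, O
Why: Pinner reaction. Methanol adds to the protonated nitrile and the imidate salt is hydrolysed to the methyl ester; aryl isopropyl and methyl ethers are stable to methanolic HCl at room temperature.

Step 4
Reactants: 6 methyl 2-(3-isopropoxy-4,5-dimethoxyphenyl)acetate; 7 methyl formate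
Product: 8 methyl 2-(3-isopropoxy-4,5-dimethoxyphenyl)-3-oxopropanoate
Conditions: NaH, THF, 0 °C to rt; then aq. HCl
Reagents that add atoms: none
Why: Crossed Claisen condensation with a non-enolisable formate, driven by formation of the stabilised enolate of the product. Methyl formate matches the methyl ester, so no alkoxy exchange can occur.

Step 5
Reactants: 9 2-methoxyresorcinol
Product: 10 1,3-di-isopropoxy-2-methoxybenzene
Conditions: 2-bromopropane, K2CO3, DMF, 70 °C
Reagents that add atoms: 2-bromopropane, CC(C)Br
Why: Double Williamson alkylation of the two equivalent phenols. The product keeps the mirror symmetry on which the later ortho-functionalisation relies.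

Step 6
Reactants: 10 1,3-di-isopropoxy-2-methoxybenzene
Product: 12 3,5-di-isopropoxy-4-methoxyphenol, via aryl pinacol boronate 11 (not isolated)
Conditions: [Ir(OMe)(cod)]2 (cat.), dtbpy (cat.), B2pin2, THF, 80 °C; then 30% H2O2, aq. NaOH, 0 °C
Reagents that add atoms: hydrogen peroxide, OO (the phenol oxygen); bis(pinacolato)diboron, CC1(C)OB(OC1(C)C)B1OC(C)(C)C(C)(C)O1 (boron of intermediate 11 only)
Why: Iridium-catalysed C–H borylation is sterically controlled, and C5 of 10 is the only ring C–H without an ortho substituent. Oxidation of the C–B bond then gives the symmetric phenol in one pot.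

Step 7
Reactants: 12 3,5-di-isopropoxy-4-methoxyphenol
Product: 13 2-bromo-3,5-di-isopropoxy-4-methoxyphenol
Conditions: NBS (1.0 equiv), CH2Cl2, −78 to 0 °C
Reagents that add atoms: N-bromosuccinimide, O=C1CCC(=O)N1Br
Why: Electrophilic aromatic bromination ortho to the phenol. The two free positions of 12 are equivalent, so only mono- against di-bromination has to be controlled, which low temperature and one equivalent of NBS should do.

Step 8
Reactants: 13 2-bromo-3,5-di-isopropoxy-4-methoxyphenol
Product: 16 3,5-di-isopropoxy-4-methoxy-2-(trimethylsilyl)phenyl trifluoromethanesulfonate, via silyl ether 14 (not isolated), via lithium phenoxide 15 (not isolated)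
Conditions: HMDS, THF, 65 °C, then evaporation; n-BuLi, THF, −78 °C; Tf2O, −78 °C to rt
Reagents that add atoms: hexamethyldisilazane, C[Si](C)(C)N[Si](C)(C)C; trifluoromethanesulfonic anhydride, O=S(=O)(OS(=O)(=O)C(F)(F)F)C(F)(F)F
Why: Standard entry to ortho-silylaryl triflates. O-Silylation and bromine–lithium exchange are followed by a 1,3-shift of silicon from oxygen to carbon (retro-Brook rearrangement), and the resulting phenoxide is triflated in the same flask.

Step 9
Reactants: 16 3,5-di-isopropoxy-4-methoxy-2-(trimethylsilyl)phenyl trifluoromethanesulfonate; 8 methyl 2-(3-isopropoxy-4,5-dimethoxyphenyl)-3-oxopropanoate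
Product: 18 5,7-di-isopropoxy-6-methoxy-3-(3-isopropoxy-4,5-dimethoxyphenyl)-4H-chromen-4-one, via 3,5-di-isopropoxy-4-methoxybenzyne 17 (not isolated)
Conditions: CsF (4 equiv), THF, 65 °C, slow addition of 16
Reagents that add atoms: none
Why: Proposed new method: fluoride attacks the silicon of 16 and triflate leaves, giving aryne 17, while CsF also converts 8 into its caesium enolate. The single isopropoxy group beside the triple bond (the future C5 oxygen) polarises and bends the aryne so that a nucleophile adds to the remote carbon (future C8a) and the carbanion develops at the carbon next to the C–O bond (future C4a), where it is stabilised inductively; keeping C8 as C–H leaves this bias unopposed. The enolate oxygen sits on an unhindered CH and should add in preference to the enolate carbon, which is tertiary, aryl-substituted and conjugated; this O- over C-arylation is the first selectivity the step needs and the less secured one. The ortho-aryl anion then attacks the ester carbonyl held cis to the aryloxy group in the Z-enol ether (6-exo-trig, forming C4–C4a), and loss of methoxide gives the chromone, so O1–C8a, C4–C4a and ring C are made in one operation. The closest known reaction type is the coupling of ortho-hydroxybenzoate esters with arynes to give xanthones, where a phenoxide adds to the aryne and the aryl anion acylates on the neighbouring ester; here the oxygen nucleophile is an ambident enolate whose double-bond geometry is not fixed by a ring. The known competing path for 1,3-dicarbonyl compounds is C-arylation followed by insertion into the C–C(=O) bond, which the substitution at the enolate carbon is meant to suppress. THF at 65 °C is chosen because a poorly proton-donating medium favours acylation of the aryl anion over its protonation. No stereocentre is formed.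

Step 10
Reactants: 18 5,7-di-isopropoxy-6-methoxy-3-(3-isopropoxy-4,5-dimethoxyphenyl)-4H-chromen-4-one
Product: 19 5-hydroxy-7-isopropoxy-6-methoxy-3-(3-isopropoxy-4,5-dimethoxyphenyl)-4H-chromen-4-one
Conditions: BCl3 (1.1 equiv), CH2Cl2, −78 °C; then H2O
Reagents that add atoms: none
Why: Chelation-controlled Lewis-acid dealkylation. One equivalent of BCl3 is bound first by the strongly basic pyranone carbonyl and cleaves the peri C5 isopropyl ether through a six-membered chelate, while the C7 and C3' ethers should not react at −78 °C.

Step 11
Reactants: 19 5-hydroxy-7-isopropoxy-6-methoxy-3-(3-isopropoxy-4,5-dimethoxyphenyl)-4H-chromen-4-one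
Product: 21 5,8-dihydroxy-7-isopropoxy-6-methoxy-3-(3-isopropoxy-4,5-dimethoxyphenyl)-4H-chromen-4-one, via aryl potassium sulfate 20 (not isolated)
Conditions: K2S2O8, aq. KOH, pyridine, 15 °C to rt; then aq. HCl, Na2SO3, 80 °C
Reagents that add atoms: potassium peroxodisulfate, [K+].[K+].[O-]S(=O)(=O)OOS(=O)(=O)[O-]
Why: Elbs persulfate oxidation, the classical para-hydroxylation of 5-hydroxychromones. The C5 phenoxide attacks the peroxide oxygen through C8, its only free para position, and the aryl sulfate is hydrolysed by acid; ring B has no free phenol and should not react.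

Step 12
Reactants: 21 5,8-dihydroxy-7-isopropoxy-6-methoxy-3-(3-isopropoxy-4,5-dimethoxyphenyl)-4H-chromen-4-one
Product: 22 5,7,8-trihydroxy-3-(3-hydroxy-4,5-dimethoxyphenyl)-6-methoxy-4H-chromen-4-one
Conditions: BCl3 (excess), CH2Cl2, −78 to 0 °C; then MeOH/H2O, under argon
Reagents that add atoms: none
Why: Lewis-acid cleavage of the two remaining isopropyl ethers, which ionise far more readily than methyl ethers, so the three methoxy groups should be kept. The conditions are acidic and non-oxidising, as the 5,8-hydroquinone requires.

## Compound list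

1 | 3-hydroxy-4,5-dimethoxybenzaldehyde | COc1cc(C=O)cc(O)c1OC | starting material
2 | 3-isopropoxy-4,5-dimethoxybenzaldehyde | COc1cc(C=O)cc(OC(C)C)c1OC | intermediate
3 | N-[2-(3-isopropoxy-4,5-dimethoxyphenyl)-1-tosylethenyl]formamide (alkene geometry not defined) | O=CNC(=Cc1cc(OC)c(OC)c(OC(C)C)c1)S(=O)(=O)c1ccc(C)cc1 | intermediate (not isolated)
4 | 2-(3-isopropoxy-4,5-dimethoxyphenyl)acetonitrile | COc1cc(CC#N)cc(OC(C)C)c1OC | intermediate
5 | methyl 2-(3-isopropoxy-4,5-dimethoxyphenyl)acetimidate hydrochloride | Cl.COC(=N)Cc1cc(OC)c(OC)c(OC(C)C)c1 | intermediate (not isolated)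
6 | methyl 2-(3-isopropoxy-4,5-dimethoxyphenyl)acetate | COC(=O)Cc1cc(OC)c(OC)c(OC(C)C)c1 | intermediate
7 | methyl formate | COC=O | starting material
8 | methyl 2-(3-isopropoxy-4,5-dimethoxyphenyl)-3-oxopropanoate (racemic, in equilibrium with its Z-enol) | COC(=O)C(C=O)c1cc(OC)c(OC)c(OC(C)C)c1 | intermediate
9 | 2-methoxyresorcinol (2-methoxybenzene-1,3-diol) | COc1c(O)cccc1O | starting material
10 | 1,3-di-isopropoxy-2-methoxybenzene | COc1c(OC(C)C)cccc1OC(C)C | intermediate
11 | 2-(3,5-di-isopropoxy-4-methoxyphenyl)-4,4,5,5-tetramethyl-1,3,2-dioxaborolane | COc1c(OC(C)C)cc(B2OC(C)(C)C(C)(C)O2)cc1OC(C)C | intermediate (not isolated)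
12 | 3,5-di-isopropoxy-4-methoxyphenol | COc1c(OC(C)C)cc(O)cc1OC(C)C | intermediate
13 | 2-bromo-3,5-di-isopropoxy-4-methoxyphenol | COc1c(OC(C)C)cc(O)c(Br)c1OC(C)C | intermediate
14 | (2-bromo-3,5-di-isopropoxy-4-methoxyphenoxy)trimethylsilane | COc1c(OC(C)C)cc(O[Si](C)(C)C)c(Br)c1OC(C)C | intermediate (not isolated)
15 | lithium 3,5-di-isopropoxy-4-methoxy-2-(trimethylsilyl)phenoxide | [Li+].[O-]c1cc(OC(C)C)c(OC)c(OC(C)C)c1[Si](C)(C)C | intermediate (not isolated)
16 | 3,5-di-isopropoxy-4-methoxy-2-(trimethylsilyl)phenyl trifluoromethanesulfonate | COc1c(OC(C)C)cc(OS(=O)(=O)C(F)(F)F)c([Si](C)(C)C)c1OC(C)C | intermediate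
17 | 3,5-di-isopropoxy-4-methoxybenzyne | COC1=C(OC(C)C)C#CC=C1OC(C)C | intermediate (not isolated)
18 | 5,7-di-isopropoxy-6-methoxy-3-(3-isopropoxy-4,5-dimethoxyphenyl)-4H-chromen-4-one | COc1c(OC(C)C)cc2occ(-c3cc(OC)c(OC)c(OC(C)C)c3)c(=O)c2c1OC(C)C | intermediate
19 | 5-hydroxy-7-isopropoxy-6-methoxy-3-(3-isopropoxy-4,5-dimethoxyphenyl)-4H-chromen-4-one | COc1c(OC(C)C)cc2occ(-c3cc(OC)c(OC)c(OC(C)C)c3)c(=O)c2c1O | intermediate
20 | potassium 5-hydroxy-7-isopropoxy-6-methoxy-3-(3-isopropoxy-4,5-dimethoxyphenyl)-4-oxo-4H-chromen-8-yl sulfate | COc1c(OC(C)C)c(OS(=O)(=O)[O-])c2occ(-c3cc(OC)c(OC)c(OC(C)C)c3)c(=O)c2c1O.[K+] | intermediate (not isolated)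
21 | 5,8-dihydroxy-7-isopropoxy-6-methoxy-3-(3-isopropoxy-4,5-dimethoxyphenyl)-4H-chromen-4-one | COc1c(OC(C)C)c(O)c2occ(-c3cc(OC)c(OC)c(OC(C)C)c3)c(=O)c2c1O | intermediate
22 | 5,7,8-trihydroxy-3-(3-hydroxy-4,5-dimethoxyphenyl)-6-methoxy-4H-chromen-4-one (5,7,8,3'-tetrahydroxy-6,4',5'-trimethoxyisoflavone) | COc1cc(-c2coc3c(O)c(O)c(OC)c(O)c3c2=O)cc(O)c1OC | target

## Step count and risk

Total step count: 12. Longest linear sequence: 8 steps (steps 1–4 or steps 5–8, then steps 9–12).

**Step 9 (key step, the only step marked as a proposed new method).**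
- What may go wrong: C-arylation of the enolate followed by insertion of the aryne into the C–CHO bond; protonation of the aryl anion before it acylates, which is certain for any O-arylation that occurs through the E-enolate; deformylation of 8 by the methoxide set free; partial loss of regiocontrol in the addition to the aryne.
- Fallback (known chemistry), from phenol 12 and nitrile 4, returning at 18: Houben–Hoesch acylation of 12 with 4 (ZnCl2, HCl gas, Et2O, 0 °C) should give the ketiminium salt 1-(2-hydroxy-4,6-di-isopropoxy-5-methoxyphenyl)-2-(3-isopropoxy-4,5-dimethoxyphenyl)ethan-1-iminium chloride F1. Warm water hydrolyses it to the deoxybenzoin 1-(2-hydroxy-4,6-di-isopropoxy-5-methoxyphenyl)-2-(3-isopropoxy-4,5-dimethoxyphenyl)ethan-1-one F2. Because 12 is symmetric, its two ortho positions are the same and only one ketone can form. Heating F2 with N,N-dimethylformamide dimethyl acetal in toluene adds C2 and closes ring C to 18. This gives up the two-bond convergence but needs only classical reactions.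

**Step 11 (Elbs oxidation).**
- What may go wrong: low conversion, usual for persulfate oxidations of chelated phenols, and opening of ring C by hydroxide at C2 during the alkaline phase.
- Fallback, from 19, returning at 21: bromination of 19 at C8, its only free ring A position and para to the phenol (NBS, MeCN, 0 °C), should give 8-bromo-5-hydroxy-7-isopropoxy-6-methoxy-3-(3-isopropoxy-4,5-dimethoxyphenyl)-4H-chromen-4-one F3. Palladium-catalysed C–O coupling with (E)-benzaldehyde oxime as a hydroxide surrogate (Pd2(dba)3, tBuBrettPhos, Cs2CO3, DMF, 80 °C) passes through the O-aryl oxime 5-hydroxy-7-isopropoxy-6-methoxy-3-(3-isopropoxy-4,5-dimethoxyphenyl)-8-{[(E)-benzylideneamino]oxy}-4H-chromen-4-one F4 (not isolated). F4 loses benzonitrile under the same weakly basic conditions and gives 21 without aqueous alkali.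

**Step 10 (selective C5 dealkylation).**
- What may go wrong: loss of selectivity among the three isopropyl ethers; cleavage of the ring B ether would expose a phenol that the Elbs step would also oxidise.
- Fallback, from 18, returning at 19: excess BCl3 (CH2Cl2, −78 to 0 °C) removes all three isopropyl groups to give 5,7-dihydroxy-3-(3-hydroxy-4,5-dimethoxyphenyl)-6-methoxy-4H-chromen-4-one F5. Alkylation with 2-bromopropane (2 equiv, K2CO3, DMF, 40 °C) then re-etherifies the C7 and C3' phenols. The C5 hydroxyl, hydrogen-bonded to the carbonyl, is the least nucleophilic and should stay free, giving 19.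

**Step 12 (final deprotection).**
- What may go wrong: over-dealkylation, in particular loss of the C6 methyl ether flanked by two boron-bound phenoxides, and aerial oxidation of the hydroquinone during aqueous work-up.
- Fallback, from 18, ending at 22: triol F5 (made as above) is benzylated at the two non-chelated phenols (benzyl bromide, K2CO3, acetone) to give 7-(benzyloxy)-3-[3-(benzyloxy)-4,5-dimethoxyphenyl]-5-hydroxy-6-methoxy-4H-chromen-4-one F6. Elbs oxidation as in step 11 gives, through potassium 7-(benzyloxy)-3-[3-(benzyloxy)-4,5-dimethoxyphenyl]-5-hydroxy-6-methoxy-4-oxo-4H-chromen-8-yl sulfate F7 (not isolated), 7-(benzyloxy)-3-[3-(benzyloxy)-4,5-dimethoxyphenyl]-5,8-dihydroxy-6-methoxy-4H-chromen-4-one F8. Hydrogenolysis (H2, Pd/C, EtOAc/MeOH) then frees 22 under neutral conditions, with filtration under argon as the only work-up.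

**Step 7 (bromination).**
- What may go wrong: double bromination, or oxidation of the very electron-rich para-alkoxyphenol by NBS.
- Fallback, from 12, returning at 16 (it replaces steps 7 and 8): 12 is converted with N,N-diethylcarbamoyl chloride (K2CO3, MeCN) into 3,5-di-isopropoxy-4-methoxyphenyl N,N-diethylcarbamate F9. Directed ortho-lithiation between the carbamate and the isopropoxy group (s-BuLi, TMEDA, THF, −78 °C, TMSCl present) gives 3,5-di-isopropoxy-4-methoxy-2-(trimethylsilyl)phenyl N,N-diethylcarbamate F10. Reductive cleavage of the carbamate (LiAlH4, THF, 0 °C) gives 3,5-di-isopropoxy-4-methoxy-2-(trimethylsilyl)phenol F11, and triflation (Tf2O, pyridine, CH2Cl2, 0 °C) gives 16. No electrophilic halogenation or oxidant is involved.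

## Further compounds

F1 | step 9 | 1-(2-hydroxy-4,6-di-isopropoxy-5-methoxyphenyl)-2-(3-isopropoxy-4,5-dimethoxyphenyl)ethan-1-iminium chloride | Cl.COc1c(OC(C)C)cc(O)c(C(=N)Cc2cc(OC)c(OC)c(OC(C)C)c2)c1OC(C)C
F2 | step 9 | 1-(2-hydroxy-4,6-di-isopropoxy-5-methoxyphenyl)-2-(3-isopropoxy-4,5-dimethoxyphenyl)ethan-1-one | COc1c(OC(C)C)cc(O)c(C(=O)Cc2cc(OC)c(OC)c(OC(C)C)c2)c1OC(C)C
F3 | step 11 | 8-bromo-5-hydroxy-7-isopropoxy-6-methoxy-3-(3-isopropoxy-4,5-dimethoxyphenyl)-4H-chromen-4-one | COc1c(OC(C)C)c(Br)c2occ(-c3cc(OC)c(OC)c(OC(C)C)c3)c(=O)c2c1O
F4 | step 11 | 5-hydroxy-7-isopropoxy-6-methoxy-3-(3-isopropoxy-4,5-dimethoxyphenyl)-8-{[(E)-benzylideneamino]oxy}-4H-chromen-4-one | COc1c(OC(C)C)c(O/N=C/c4ccccc4)c2occ(-c3cc(OC)c(OC)c(OC(C)C)c3)c(=O)c2c1O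
F5 | step 10 | 5,7-dihydroxy-3-(3-hydroxy-4,5-dimethoxyphenyl)-6-methoxy-4H-chromen-4-one | COc1c(O)cc2occ(-c3cc(OC)c(OC)c(O)c3)c(=O)c2c1O
F6 | step 12 | 7-(benzyloxy)-3-[3-(benzyloxy)-4,5-dimethoxyphenyl]-5-hydroxy-6-methoxy-4H-chromen-4-one | COc1c(OCc4ccccc4)cc2occ(-c3cc(OC)c(OC)c(OCc5ccccc5)c3)c(=O)c2c1O
F7 | step 12 | potassium 7-(benzyloxy)-3-[3-(benzyloxy)-4,5-dimethoxyphenyl]-5-hydroxy-6-methoxy-4-oxo-4H-chromen-8-yl sulfate | COc1c(OCc4ccccc4)c(OS(=O)(=O)[O-])c2occ(-c3cc(OC)c(OC)c(OCc5ccccc5)c3)c(=O)c2c1O.[K+]
F8 | step 12 | 7-(benzyloxy)-3-[3-(benzyloxy)-4,5-dimethoxyphenyl]-5,8-dihydroxy-6-methoxy-4H-chromen-4-one | COc1c(OCc4ccccc4)c(O)c2occ(-c3cc(OC)c(OC)c(OCc5ccccc5)c3)c(=O)c2c1O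
F9 | step 7 | 3,5-di-isopropoxy-4-methoxyphenyl N,N-diethylcarbamate | CCN(CC)C(=O)Oc1cc(OC(C)C)c(OC)c(OC(C)C)c1
F10 | step 7 | 3,5-di-isopropoxy-4-methoxy-2-(trimethylsilyl)phenyl N,N-diethylcarbamate | CCN(CC)C(=O)Oc1cc(OC(C)C)c(OC)c(OC(C)C)c1[Si](C)(C)C
F11 | step 7 | 3,5-di-isopropoxy-4-methoxy-2-(trimethylsilyl)phenol | COc1c(OC(C)C)cc(O)c([Si](C)(C)C)c1OC(C)C
A1 | alternative 1 | 5,7-dihydroxy-6-methoxy-8-(methoxymethoxy)-3-[3-(methoxymethoxy)-4,5-dimethoxyphenyl]-4H-chromen-4-one | COCOc1c(O)c(OC)c(O)c2c(=O)c(-c3cc(OC)c(OC)c(OCOC)c3)coc12
A2 | alternative 1 | methyl 2-methoxy-4-(methoxymethoxy)-4-{5-[3-(methoxymethoxy)-4,5-dimethoxyphenyl]-4-oxo-4H-pyran-2-yl}-3-oxobutanoate (mixture of stereoisomers) | COCOC(C(=O)C(OC)C(=O)OC)c1cc(=O)c(-c2cc(OC)c(OC)c(OCOC)c2)co1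
A3 | alternative 2 | racemic 3-hydroxy-5,7,8-tri-isopropoxy-6-methoxy-3-(3-isopropoxy-4,5-dimethoxyphenyl)chroman-4-one | COc1c(OC(C)C)c(OC(C)C)c2OCC(O)(c3cc(OC)c(OC)c(OC(C)C)c3)C(=O)c2c1OC(C)C
A4 | alternative 2 | 3,4,6-tri-isopropoxy-5-methoxy-2-[2-(3-isopropoxy-4,5-dimethoxyphenyl)-2-oxoethoxy]benzaldehyde | O=Cc1c(OCC(=O)c2cc(OC)c(OC)c(OC(C)C)c2)c(OC(C)C)c(OC(C)C)c(OC)c1OC(C)C
A5 | alternative 2 | 5,7,8-tri-isopropoxy-6-methoxy-3-(3-isopropoxy-4,5-dimethoxyphenyl)-4H-chromen-4-one | COc1c(OC(C)C)c(OC(C)C)c2occ(-c3cc(OC)c(OC)c(OC(C)C)c3)c(=O)c2c1OC(C)C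
A6 | alternative 3 | 5,8-dihydroxy-7-isopropoxy-6-methoxy-3-(3-isopropoxy-4,5-dimethoxyphenyl)-4H-chromen-4-one (identical with 21) | COc1c(O)c2c(=O)c(-c3cc(OC)c(OC)c(OC(C)C)c3)coc2c(O)c1OC(C)C
A7 | alternative 3 | racemic 4-hydroxy-2-isopropoxy-3-methoxy-4-[5-(3-isopropoxy-4,5-dimethoxyphenyl)-4-oxo-4H-pyran-3-yl]cyclobut-2-en-1-one | COC1=C(OC(C)C)C(=O)C1(O)c1cocc(-c2cc(OC)c(OC)c(OC(C)C)c2)c1=O
A8 | alternative 3 | 3-isopropoxy-4-methoxycyclobut-3-ene-1,2-dione | COC1=C(OC(C)C)C(=O)C1=O
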